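**Plan**
Numbering: ring A is the guaiacyl ring on C7, and ring B is the 2,6-dimethoxy-4-(hydroxymethyl)phenyl ring on the C8 oxygen. The chain is C7 (benzylic CHOH), C8 (CH–OAr), C9 (CH2OH).
Enabling feature: C8 alone is bonded to the ring B ether oxygen, to C7 and to C9. It therefore equals the carbene carbon of a diazoacetate whose ester carbon is C9.
Retrosynthesis: C9–OH, the ring B CH2OH and the ring A phenol go back to an ethyl ester, a methyl ester and an acetate. C8–O(ring B) and C7–C8 are then cut together.
Forward: no ring is formed and both arenes are bought. Step 1 joins ethyl diazoacetate 1 (C8–C9), methyl syringate 2 (ring B and its O) and vanillin acetate 3 (ring A, C7); step 2 is one global hydride reduction.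
Stereochemistry: C7 and C8 both arise in step 1 inside the pocket of a chiral phosphoric acid (anti = erythro, 2R,3R in the ester). They pass untouched into the (7R,8S) target.

Key step: step 1

Assumption: no precedent on this substrate pair fixes the sense of induction of the acid, so TRIP is defined as the enantiomer that gives 6, and a first run shows which one that is.

**Step 1**
Reactants: 1 ethyl diazoacetate; 2 methyl syringate (methyl 4-hydroxy-3,5-dimethoxybenzoate); 3 vanillin acetate (4-formyl-2-methoxyphenyl acetate)
Product: 6 ethyl (2R,3R)-3-(4-acetoxy-3-methoxyphenyl)-2-[2,6-dimethoxy-4-(methoxycarbonyl)phenoxy]-3-hydroxypropanoate (erythro), via oxonium ylide 4 (not isolated), via enol 5 (not isolated)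
Conditions: Rh2(OAc)4 (1 mol %), TRIP (10 mol %, enantiomer giving the (2R,3R)-ester), 4 Å MS, CH2Cl2, 0 °C; 1 (1.2 equiv) added by syringe pump over 6 h to 2 (1.0 equiv) and 3 (2.0 equiv)
Reagents that add atoms: none
Why: Proposed new method: Rh2(OAc)4 expels N2 from 1, the phenolic oxygen of 2 adds to the electrophilic carbene carbon (the future C8) to give oxonium ylide 4, a 1,4-proton shift from O+–H to the cis ester carbonyl oxygen gives the (E)-enol 5, and 5 attacks aldehyde 3 through C8 while the phosphoric acid bridges the enol O–H with its P=O group and the aldehyde oxygen with its P–OH group. The closest known reaction type is the oxonium-ylide trapping reaction, the Rh(II) and chiral Brønsted or Lewis acid co-catalysed three-component coupling of aryldiazoacetates, alcohols and aldehydes or imines, whose scope does not yet hold the pair of an α-unsubstituted diazoacetate and a phenol. The step forms two open-chain bonds, C8–O(ring B) and C7–C8, and closes no ring. C7 should become R by attack on the Si face of the acid-bound aldehyde and C8 (C2 of the ester) should become R by reaction at its Re face, both faces being picked by the 3,3'-aryl walls of the acid, while the anti (erythro) relation should come from the bridged arrangement that turns ring A away from the bulky 2,6-dimethoxyaryloxy group. The step needs C–C bond formation to outrun the proton shift to C8, oxygen attack to outrun attack on ring B carbons, and the phenol to outrun the aldehyde oxygen as carbene acceptor. In 2 the two ortho methoxy groups shield the neighbouring ring carbons and offer hydrogen-bond acceptors for the mobile proton and the para ester deactivates ring B, in 3 the acetate makes the carbonyl carbon more electrophilic, its oxygen less nucleophilic and the product carbinol less prone to acid ionisation, and slow addition of 1 to an excess of 3 keeps interception ahead of the unimolecular shift.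

**Step 2**
Reactants: 6 ethyl (2R,3R)-3-(4-acetoxy-3-methoxyphenyl)-2-[2,6-dimethoxy-4-(methoxycarbonyl)phenoxy]-3-hydroxypropanoate
Product: 7 (1R,2S)-1-(4-hydroxy-3-methoxyphenyl)-2-[4-(hydroxymethyl)-2,6-dimethoxyphenoxy]propane-1,3-diol (7R,8S, erythro; the target)
Conditions: 6 added to LiAlH4 (4 equiv), THF, 0 °C → rt; cold aq. Rochelle salt work-up at pH 6–7
Reagents that add atoms: none
Why: LiAlH4 ester reduction, the customary closing step for α-aryloxy-β-hydroxy esters of the β-O-4 type, should turn the C9 ethyl ester and the ring B methyl ester into CH2OH and cleave the phenolic acetate in the same operation without touching a bond at C7 or C8, so both centres persist (the C8 descriptor changes from R to S only because CH2OH ranks below C7), provided that reduction at 0 °C outpaces retro-aldol cleavage and the work-up stays near neutral.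

**Compound list**
1 | ethyl diazoacetate | CCOC(=O)C=[N+]=[N-] | starting material
2 | methyl syringate (methyl 4-hydroxy-3,5-dimethoxybenzoate) | COC(=O)c1cc(OC)c(O)c(OC)c1 | starting material
3 | vanillin acetate (4-formyl-2-methoxyphenyl acetate) | CC(=O)Oc1ccc(C=O)cc1OC | starting material
4 | oxonium ylide, [2,6-dimethoxy-4-(methoxycarbonyl)phenyl](2-ethoxy-2-oxoethan-1-id-1-yl)oxonium (rhodium-associated in the flask, drawn metal-free) | CCOC(=O)[CH-][OH+]c1c(OC)cc(C(=O)OC)cc1OC | intermediate
5 | enol, methyl 4-{[(E)-2-ethoxy-2-hydroxyethenyl]oxy}-3,5-dimethoxybenzoate (OH cis to the aryloxy group) | CCO/C(O)=C/Oc1c(OC)cc(C(=O)OC)cc1OC | intermediate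
6 | ethyl (2R,3R)-3-(4-acetoxy-3-methoxyphenyl)-2-[2,6-dimethoxy-4-(methoxycarbonyl)phenoxy]-3-hydroxypropanoate | COc1cc([C@@H](O)[C@H](C(=O)OCC)Oc2c(OC)cc(C(=O)OC)cc2OC)ccc1OC(C)=O | intermediate
7 | (1R,2S)-1-(4-hydroxy-3-methoxyphenyl)-2-[4-(hydroxymethyl)-2,6-dimethoxyphenoxy]propane-1,3-diol | COc1cc([C@@H](O)[C@H](CO)Oc2c(OC)cc(CO)cc2OC)ccc1O | target

Total step count: 2
Longest linear sequence: 2 steps

**Steps most likely to fail** (the route holds only two steps, so the ranking ends after the second)

1. Step 1 (bears the label Proposed new method).
   - What may go wrong: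
     - The mobile proton of 4 and 5 may reach C8 before C8 reaches the aldehyde, leaving only formal O–H insertion.
     - The carbene may be drained by the aldehyde oxygen (carbonyl-ylide chemistry) or by the P–OH group of the acid.
     - Face selection and anti/syn selection in the acid pocket may be poor.
   - Fallback: known chemistry that forms the two bonds one after the other and then resolves. It sets out from 1 and 2 and comes back at 6. Rh2(OAc)4-catalysed O–H insertion of 1 into 2 (CH2Cl2, rt, no aldehyde, no chiral acid) should give ethyl 2-[2,6-dimethoxy-4-(methoxycarbonyl)phenoxy]acetate F1, which sets C8–O alone. Deprotonation with LDA in THF at −78 °C and addition of 3 then forms C7–C8. This is the erythro-favouring lithium-enolate aldol addition that is standard for β-O-4 model compounds. An AcOH quench at −78 °C keeps the aldolate from attacking the aryl acetate. After the threo pair is removed by chromatography, the erythro racemate consists of 6 and its mirror image, ethyl (2S,3S)-3-(4-acetoxy-3-methoxyphenyl)-2-[2,6-dimethoxy-4-(methoxycarbonyl)phenoxy]-3-hydroxypropanoate F2. Preparative HPLC on a cellulose tris(3,5-dimethylphenylcarbamate) phase should separate the two, and 6 goes on to step 2.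

2. Step 2.
   - What may go wrong:
     - The aluminium aldolate may undergo retro-aldol cleavage or epimerise at C8 before the C9 ester is reduced.
     - The C7 oxygen may be lost through quinone-methide formation once the phenoxide is unmasked.
     - The polar product may stay on the aluminium salts.
   - Fallback: it sets out from 6 and comes back at 7, and it caps the carbinol before any hydride is used. TBSOTf and 2,6-lutidine in CH2Cl2 at 0 °C should give ethyl (2R,3R)-3-(4-acetoxy-3-methoxyphenyl)-3-(tert-butyldimethylsilyloxy)-2-[2,6-dimethoxy-4-(methoxycarbonyl)phenoxy]propanoate F3, which can neither fragment by retro-aldol nor expel its C7 oxygen. Excess DIBAL-H (CH2Cl2, −78 → 0 °C) should reduce both esters and remove the acetate. The product is 4-[(1R,2S)-1-(tert-butyldimethylsilyloxy)-3-hydroxy-2-[4-(hydroxymethyl)-2,6-dimethoxyphenoxy]propyl]-2-methoxyphenol F4, which is less polar and easier to purify. TBAF buffered with AcOH in THF at 0 °C should then free C7–OH and give 7.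

**Further compounds**
F1 | step 1 | ethyl 2-[2,6-dimethoxy-4-(methoxycarbonyl)phenoxy]acetate | CCOC(=O)COc1c(OC)cc(C(=O)OC)cc1OC
F2 | step 1 | ethyl (2S,3S)-3-(4-acetoxy-3-methoxyphenyl)-2-[2,6-dimethoxy-4-(methoxycarbonyl)phenoxy]-3-hydroxypropanoate (mirror image of 6) | COc1cc([C@H](O)[C@@H](C(=O)OCC)Oc2c(OC)cc(C(=O)OC)cc2OC)ccc1OC(C)=O
F3 | step 2 | ethyl (2R,3R)-3-(4-acetoxy-3-methoxyphenyl)-3-(tert-butyldimethylsilyloxy)-2-[2,6-dimethoxy-4-(methoxycarbonyl)phenoxy]propanoate | COc1cc([C@@H](O[Si](C)(C)C(C)(C)C)[C@H](C(=O)OCC)Oc2c(OC)cc(C(=O)OC)cc2OC)ccc1OC(C)=O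
F4 | step 2 | 4-[(1R,2S)-1-(tert-butyldimethylsilyloxy)-3-hydroxy-2-[4-(hydroxymethyl)-2,6-dimethoxyphenoxy]propyl]-2-methoxyphenol | COc1cc([C@@H](O[Si](C)(C)C(C)(C)C)[C@H](CO)Oc2c(OC)cc(CO)cc2OC)ccc1O
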